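## The problem

Compound 15 is a flavonol: a 4H-chromen-4-one (ring A benzo, ring C pyranone) with a 3,4,5-trimethoxyphenyl ring B on C2, free hydroxyls on C3 and C5, and methyl ethers on C7, C8, C3', C4' and C5'. It has no stereocenter, so nothing has to be set or relayed; the stereocenters that appear on the way (the carbinol carbon of 10 and 11, C4a of 13) are racemic and are erased, and the difficulty is purely regiochemical. Ring A is the hard part: every position is different (C5–OH, C6–H, C7–OMe, C8–OMe), and a ring C closure onto a preformed ring A with two ortho oxygens can give the 5,6,7 pattern as easily as the 5,7,8 pattern; the two series also interconvert by ring opening and reclosure in hot mineral acid, so the last steps must be mild. Of the seven phenolic or enolic oxygens only two end free: the C5 hydroxyl is chelated by the C4 carbonyl and needs no protection, whereas the enolic C3 hydroxyl needs a mask that comes off without touching five aryl methyl ethers. The γ-pyranone does not tolerate hydroxide or other hard nucleophiles at C2, the two electron-rich arenes do not tolerate halogen or strong oxidants, and a free 5,8-hydroquinone of this series would oxidise in air to the quinone. The enabling feature is that in ring A the oxygens on C5 and C8 are para, the C7 oxygen is next to C8, C6 bears hydrogen, and the ring is fused to ring C through C4a–C8a. This is the pattern obtained when a 3,4-dioxygenated cyclobut-2-enone, joined through its quaternary C4 to pyranone C6, opens to a dienylketene and closes on pyranone C5: C5 to C8 with their three oxygens come from a squarate, C4a and C8a from a finished ring C.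

## Retrosynthesis

The last bond to be cut is the acetal C–O bond on the C3 oxygen, which takes 15 back to its methoxymethyl ether 14. A mask is needed on this oxygen throughout, because the enolic hydroxyl would quench every organometallic reagent on the way. An acetal is preferred to a benzyl ether (benzylic deprotonation by a lithium amide) and to a sixth methyl ether (not separable from the other five). The forward step asks only for dilute acid, which the 5,7,8 pattern tolerates.

Ring A of 14 is cut at C4a–C5 and, in the same retrosynthetic stroke, C5 and C8 are rejoined, which folds C5–C8 into the four-membered ring of 11 (a Moore rearrangement read backwards). The neighbouring cuts in ring C (C4–C4a or O1–C2) would leave a pentasubstituted benzene with four differentiated oxygens to be made and would reopen the choice between the 5,7,8 and 5,6,7 series. This cut instead builds ring A, oxygens included, on a finished ring C. Compound 11 has one ring fewer than 14 and no free phenol. The forward reaction must open the cyclobutenone with the methoxyl of the quaternary carbon turning outward and must bond the ketene carbon to pyranone C5.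

The methyl group on the quaternary oxygen of 11 is removed to give carbinol 10 (O–CH3 cut). Methylating here, and not after ring expansion, means that the C8 oxygen never has to be distinguished from the C5 oxygen and that no air-sensitive hydroquinone is formed. It also closes the lactonisation pathway that a free hydroxyl has when the ring opens the wrong way. The forward step must etherify a hindered tertiary alcohol without a base strong enough to cleave the strained ring.

The bond between the carbinol carbon of 10 and pyranone C6 (the future C8–C8a bond) is cut, giving aryl pyranone 5 as the nucleophile and semisquarate 8 as the electrophile. This is the convergent cut: each half carries all the functionality of its side. Two selectivities are asked of the forward reaction: metalation of 5 at C6, and addition to the carbonyl of 8 that is flanked by the methoxylated carbon. Only that addition places the methoxyl at C7 and hydrogen at C6.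

In 8 the vinylic C–H bond (the future C6–H) is exchanged for a C–OMe bond, which leads to the symmetrical, commercial squarate 6. The hydrogen enters as hydride by way of 7. Using 6 itself in the coupling would put a fourth methoxyl on ring A that could not be removed. The forward reaction needs mono-addition of hydride and an acid-induced transposition that keeps one methyl ester.

The bond between ring C (C2) and ring B (C1') of 5 is cut to bromopyranone 3 and boronic acid 4. Building ring C around ring B by oxidative ring expansion of a furan would take about twice as many steps and would expose ring B to halogen oxidants. A cross-coupling uses a pyranone that already carries the C3 oxygen and a commercial arylboron reagent. The forward reaction must couple faster than base attacks C2 of 3.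

Removing the acetal (O–CH2 cut) and the bromine (C2–Br cut) from 3 leads through 2 to commercial 3-hydroxy-4H-pyran-4-one 1. Bromination is placed before protection because the free enol directs the electrophile to C2. The forward steps are a monobromination and an O-alkylation.

## Roads not taken

Alternative 1: carbonylative union of the two aryl halves. The cut is C4a–C4 and C4–C3 together. The hindered iodide 1-iodo-2,3,4,6-tetramethoxybenzene A1, a carbonyl carbon taken up from the gas phase, and the enolate of 2-(benzyloxy)-1-(3,4,5-trimethoxyphenyl)ethan-1-one A2 would be joined with Pd(dba)2 (zerovalent palladium) and Xantphos to give the open 1,3-diketone A3 in one operation.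
- Merits: the plan is highly convergent, both halves are simple benzene derivatives, the C3 oxygen is in place, and a catalytic step replaces the low-temperature organolithium and cyclobutenone chemistry of the chosen plan. In these respects it is the better route.
- Weak points: A1 is di-ortho-substituted and very electron-rich (slow oxidative addition, crowded acyl–palladium intermediate), and the α-alkoxy enolate of A2 can acylate on oxygen. Above all, A3 is not yet a flavone. One of the two methoxyls ortho to the ketone must be cleaved and cyclised, and the other cleaved and kept as the C5 hydroxyl. Closure through the methoxyl that has a methoxyl neighbour gives the 5,7,8 series; closure through the other gives the 5,6,7 isomer. Lewis-acid demethylation does not distinguish them reliably, and acid cyclodehydration invites their interconversion.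
- Comparison: Alternative 1 is probably as short as the chosen plan up to A3 and easier to run, but its end game carries a regiochemical risk. The chosen plan has more delicate intermediates, but ring A can form with only one pattern, fixed by which carbonyl of 8 is attacked and by the single free position next to C6 of the pyranone.

Alternative 2: iodocyclisation of an ynone. The cut is O1–C2, with the C3–I bond formed in the same event. ICl would activate the triple bond of 3,4,5-trimethoxy-2-[3-(3,4,5-trimethoxyphenyl)prop-2-ynoyl]phenyl methanesulfonate A4. The ortho methoxyl oxygen attacks, chloride removes its methyl group, and the 3-iodochromone A5 results. The C5 oxygen is carried as a mesylate so that only one oxygen can close the ring.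
- Merits: the ring closure is mild, well established for 2-methoxyaryl ynones, and regiochemically unambiguous. It is better precedented than the key step of the chosen plan and equal to it in certainty about the ring A pattern.
- Weak points: A4 contains ring A as a pentasubstituted benzene with four differentiated oxygens, which has to be made first; this is the task the chosen plan avoids. ICl is also an aromatic iodinating agent, and both ring B and C6 of ring A are strongly activated. The C3 iodide of A5 must still be turned into a hydroxyl by a further metal-mediated step on a hindered vinylogous acyl iodide. The mesylate must be removed by a nucleophile or base, which ring C tolerates poorly.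
- Comparison: the chosen plan has the C3 oxygen in place from its first step, prefabricates no ring A, and ends with one acid deprotection.

Alternative 3: acylium closure of a preformed aryl vinyl ether. The cut is C4–C4a. (2E)-2-(Benzyloxy)-3-[5-(benzyloxy)-2,3-dimethoxyphenoxy]-3-(3,4,5-trimethoxyphenyl)prop-2-enoic acid A6, activated as its mixed anhydride with (CF3CO)2O, would acylate the one free position ortho to the ether oxygen. The product is 3,5-bis(benzyloxy)-7,8-dimethoxy-2-(3,4,5-trimethoxyphenyl)-4H-chromen-4-one A7, and a single hydrogenolysis would then free both hydroxyls.
- Merits: the site of closure is unambiguous because the other ortho position carries a methoxyl, and the ring position is highly activated. The end game, one neutral hydrogenolysis, is gentler than the acid step of the chosen plan and just as short.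
- Weak points: the difficulty is moved into A6. It is a tetrasubstituted enol ether with defined geometry (carboxyl cis to the aryloxy group) that would have to be assembled by addition–elimination from a hindered, non-commercial ring A phenol. It would then have to survive a strongly acidic anhydride medium, in which vinyl ether cleavage back to the phenol and loss of the benzyl ether on the activated ring are both likely.
- Comparison: most of the steps of Alternative 3 would be spent on the ring A phenol and on A6. The chosen plan draws ring A from one commercial four-carbon unit.

Key step: step 7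

Remark on the chemistry: pyranone positions are cited with the locants of 5 (O1, C2 aryl, C3 OMOM, C4 carbonyl, C5–H, C6–H), although the substituent names in 9 to 12 number the same ring from its point of attachment; 1, 4, 6 and solutions of LiTMP and LiAlH(OtBu)3 are taken as purchased.

## Route

Step 1
Reactants: 1 3-hydroxy-4H-pyran-4-one (pyromeconic acid)
Product: 2 2-bromo-3-hydroxy-4H-pyran-4-one
Conditions: NBS (1.0 equiv), MeCN, 0 °C → rt
Reagents that add atoms: N-bromosuccinimide, O=C1CCC(=O)N1Br
Why: Electrophilic bromination of an enol: 1 is the enol form of a cyclic 1,2-dicarbonyl compound, and C2, the enol β-carbon ortho to the hydroxyl, is the position at which 3-hydroxy-4-pyranones take up electrophiles (halogen, Mannich and hydroxymethyl groups); one equivalent of NBS at low temperature should leave C5 and C6 alone.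

Step 2
Reactants: 2 2-bromo-3-hydroxy-4H-pyran-4-one
Product: 3 2-bromo-3-(methoxymethoxy)-4H-pyran-4-one
Conditions: MOMCl, iPr2NEt, CH2Cl2, 0 °C → rt
Reagents that add atoms: chloromethyl methyl ether (MOMCl), COCCl
Why: O-Alkylation of the acidic enolic hydroxyl with MOMCl and a hindered amine (acetal protection); the MOM ether has no benzylic hydrogens, should withstand LiTMP, Ag2O/MeI and 140 °C, and is the one group of the later intermediates that dilute acid removes.

Step 3
Reactants: 3 2-bromo-3-(methoxymethoxy)-4H-pyran-4-one; 4 (3,4,5-trimethoxyphenyl)boronic acid
Product: 5 3-(methoxymethoxy)-2-(3,4,5-trimethoxyphenyl)-4H-pyran-4-one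
Conditions: Pd(PPh3)4 (5 mol %), K3PO4, 1,4-dioxane/H2O (10:1), 80 °C
Reagents that add atoms: none
Why: Suzuki–Miyaura coupling: the C2–Br bond is a vinylogous acyl bromide (β-bromo enone flanked by the ring oxygen), so oxidative addition to zerovalent palladium should be fast, and the electron-rich boronic acid 4 transmetalates readily; little water and a short reaction time limit attack of base on C2.

Step 4
Reactants: 6 dimethyl squarate (3,4-dimethoxycyclobut-3-ene-1,2-dione)
Product: 8 3-methoxycyclobut-3-ene-1,2-dione, via hydride adduct 7 (not isolated)
Conditions: LiAlH(OtBu)3 (1.0 equiv), THF, −78 °C; aq. HCl work-up; then conc. HCl (cat.), CH2Cl2, rt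
Reagents that add atoms: water, O
Why: The bulky hydride adds once, 1,2, to one of the two equivalent carbonyl groups of 6 to give racemic carbinol 7; acid then ionises the allylic hydroxyl, water adds to the methoxy-stabilised cation at the far end and methanol is lost (allylic transposition of a vinylogous hemiketal, so the new carbonyl oxygen comes from the aqueous acid), which is the established route from dialkyl squarates to semisquaric esters; the stereocenter of 7 disappears, and 8 should be used soon after isolation because it is moisture-sensitive.

Step 5
Reactants: 5 3-(methoxymethoxy)-2-(3,4,5-trimethoxyphenyl)-4H-pyran-4-one; 8 3-methoxycyclobut-3-ene-1,2-dione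
Product: 10 4-hydroxy-3-methoxy-4-[5-(methoxymethoxy)-4-oxo-6-(3,4,5-trimethoxyphenyl)-4H-pyran-2-yl]cyclobut-2-en-1-one (racemic), via pyranonyllithium 9 (not isolated)
Conditions: LiTMP (lithium 2,2,6,6-tetramethylpiperidide, 1.05 equiv), THF, −78 °C, 20 min; cannulate onto 8 (1.2 equiv), THF, −78 °C; sat. aq. NH4Cl
Reagents that add atoms: none
Why: Deprotonation followed by 1,2-addition: C6–H, next to the ring oxygen and β to the carbonyl, is the most acidic ring hydrogen of 5 and the site at which 4-pyranones and chromones are metalated by hindered amide bases, while LiTMP is too hindered to add to the ring; organolithium reagents add to 3-alkoxycyclobutene-1,2-diones at the carbonyl outside the vinylogous ester (the one flanked by the methoxylated carbon), which puts the methoxyl next to the new carbinol as the C7/C8 relation requires; the new stereocenter forms racemic and is destroyed in step 7.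

Step 6
Reactants: 10 4-hydroxy-3-methoxy-4-[5-(methoxymethoxy)-4-oxo-6-(3,4,5-trimethoxyphenyl)-4H-pyran-2-yl]cyclobut-2-en-1-one (racemic)
Product: 11 3,4-dimethoxy-4-[5-(methoxymethoxy)-4-oxo-6-(3,4,5-trimethoxyphenyl)-4H-pyran-2-yl]cyclobut-2-en-1-one (racemic)
Conditions: MeI (excess), Ag2O, MeCN, rt, dark
Reagents that add atoms: iodomethane, CI
Why: Purdie methylation (Ag2O/MeI) of the tertiary hydroxyl under essentially neutral conditions, the usual way to 4-methoxycyclobutenones; neither the pyranone carbonyl nor the MOM acetal reacts with MeI, and fixing the future C8 methoxyl here means that ring A is never a free hydroquinone.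

Step 7
Reactants: 11 3,4-dimethoxy-4-[5-(methoxymethoxy)-4-oxo-6-(3,4,5-trimethoxyphenyl)-4H-pyran-2-yl]cyclobut-2-en-1-one (racemic)
Product: 14 5-hydroxy-7,8-dimethoxy-3-(methoxymethoxy)-2-(3,4,5-trimethoxyphenyl)-4H-chromen-4-one, via dienylketene 12 (not isolated), via dienone 13 (not isolated)
Conditions: p-xylene (degassed, 0.02 M), 140 °C
Reagents that add atoms: none
Why: Heat opens the cyclobutenone of 11 by conrotatory 4π electrocyclic cleavage of the bond between the carbonyl carbon and the quaternary carbon; the donor methoxyl on that carbon should turn outward (torquoselectivity), so that the pyranone turns inward and lies beside the ketene in the (Z)-dienylketene 12. The ketene carbon then bonds to pyranone C5, the nucleophilic α-carbon of the vinylogous ester, in a thermal 6π electrocyclisation that forms C4a–C5 and closes ring A as a six-membered carbocycle (dienone 13). The hydrogen left on C4a of 13 lies between two carbonyl groups and should shift to oxygen at once, which makes ring A aromatic and leaves the new C5 hydroxyl chelated to the C4 carbonyl. The closest known reaction type is the Moore rearrangement of 4-aryl-, 4-heteroaryl- and 4-alkenyl-4-alkoxycyclobutenones to monoprotected hydroquinones, the pyranone C5=C6 bond here taking the part of the aryl or alkenyl π bond. No lasting stereocenter is created: the quaternary carbon of 11 and C4a of 13 both end sp2, so the racemic nature of 11 is of no consequence. The step needs site selectivity and the right sense of opening: closure can occur only at C5, the single free ring position next to C6, and a molecule that opens with the methoxyl inward can neither cyclise nor lactonise and should revert to 11 through the reversible ring opening. The substitution of ring A follows from the connectivity of 11 (ketene carbon to C5–OH, CH to C6, methoxylated alkene carbon to C7, quaternary carbon to C8–OMe), and since the C8 oxygen is already methylated the product cannot be oxidised to a quinone.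

Step 8
Reactants: 14 5-hydroxy-7,8-dimethoxy-3-(methoxymethoxy)-2-(3,4,5-trimethoxyphenyl)-4H-chromen-4-one
Product: 15 3,5-dihydroxy-7,8-dimethoxy-2-(3,4,5-trimethoxyphenyl)-4H-chromen-4-one (3,5-dihydroxy-7,8,3',4',5'-pentamethoxyflavone)
Conditions: HCl (1.25 M in MeOH), 40 °C
Reagents that add atoms: none
Why: Acid-catalysed acetal cleavage (MOM removal) by methanolysis; the aryl methyl ethers and the chelated C5 hydroxyl are inert, and the conditions are far milder than the hot HI or HBr needed for demethylation or for Wessely–Moser isomerisation of the 5,7,8 pattern.

## Compound list

1 | 3-hydroxy-4H-pyran-4-one (pyromeconic acid) | O=c1ccocc1O | starting material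
2 | 2-bromo-3-hydroxy-4H-pyran-4-one | O=c1ccoc(Br)c1O | intermediate
3 | 2-bromo-3-(methoxymethoxy)-4H-pyran-4-one | COCOc1c(Br)occc1=O | intermediate
4 | (3,4,5-trimethoxyphenyl)boronic acid | COc1cc(B(O)O)cc(OC)c1OC | starting material
5 | 3-(methoxymethoxy)-2-(3,4,5-trimethoxyphenyl)-4H-pyran-4-one | COCOc1c(-c2cc(OC)c(OC)c(OC)c2)occc1=O | intermediate
6 | dimethyl squarate (3,4-dimethoxycyclobut-3-ene-1,2-dione) | COC1=C(OC)C(=O)C1=O | starting material
7 | 4-hydroxy-2,3-dimethoxycyclobut-2-en-1-one (racemic) | COC1=C(OC)C(O)C1=O | intermediate
8 | 3-methoxycyclobut-3-ene-1,2-dione | COC1=CC(=O)C1=O | intermediate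
9 | [5-(methoxymethoxy)-4-oxo-6-(3,4,5-trimethoxyphenyl)-4H-pyran-2-yl]lithium | [Li]c1cc(=O)c(OCOC)c(-c2cc(OC)c(OC)c(OC)c2)o1 | intermediate
10 | 4-hydroxy-3-methoxy-4-[5-(methoxymethoxy)-4-oxo-6-(3,4,5-trimethoxyphenyl)-4H-pyran-2-yl]cyclobut-2-en-1-one (racemic) | COC1=CC(=O)C1(O)c1cc(=O)c(OCOC)c(-c2cc(OC)c(OC)c(OC)c2)o1 | intermediate
11 | 3,4-dimethoxy-4-[5-(methoxymethoxy)-4-oxo-6-(3,4,5-trimethoxyphenyl)-4H-pyran-2-yl]cyclobut-2-en-1-one (racemic) | COC1=CC(=O)C1(OC)c1cc(=O)c(OCOC)c(-c2cc(OC)c(OC)c(OC)c2)o1 | intermediate
12 | (3Z)-3,4-dimethoxy-4-[5-(methoxymethoxy)-4-oxo-6-(3,4,5-trimethoxyphenyl)-4H-pyran-2-yl]buta-1,3-dien-1-one | O=C=C/C(OC)=C(\c1cc(=O)c(OCOC)c(-c2cc(OC)c(OC)c(OC)c2)o1)OC | intermediate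
13 | 7,8-dimethoxy-3-(methoxymethoxy)-2-(3,4,5-trimethoxyphenyl)-4aH-chromene-4,5-dione (racemic) | O=C1C=C(OC)C(OC)=C2OC(-c3cc(OC)c(OC)c(OC)c3)=C(OCOC)C(=O)C12 | intermediate
14 | 5-hydroxy-7,8-dimethoxy-3-(methoxymethoxy)-2-(3,4,5-trimethoxyphenyl)-4H-chromen-4-one | COCOc1c(-c2cc(OC)c(OC)c(OC)c2)oc2c(OC)c(OC)cc(O)c2c1=O | intermediate
15 | 3,5-dihydroxy-7,8-dimethoxy-2-(3,4,5-trimethoxyphenyl)-4H-chromen-4-one | COc1cc(-c2oc3c(OC)c(OC)cc(O)c3c(=O)c2O)cc(OC)c1OC | target

## Step count and least certain steps

Total: 8 steps. Longest linear sequence: 7 steps (steps 1, 2, 3, 5, 6, 7, 8); step 4 is a one-step side branch.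

Step 7 (key step). The most likely failure is slow closure: bonding to C5 interrupts the conjugation of the pyranone on the way to 13, and a long-lived ketene could be lost to dimerisation or to acylation of the phenol already formed. Opening with the methoxyl inward would add to the time spent at 140 °C. The fallback keeps the disconnection but runs it at the hydroquinone oxidation level, the most widely used mode of this rearrangement, and moves the methylation behind it. It sets out from 10, which would be heated without prior methylation (degassed toluene, 110 °C, argon); the hydroxyl is the stronger outward-turning donor. The product would be 5,8-dihydroxy-7-methoxy-3-(methoxymethoxy)-2-(3,4,5-trimethoxyphenyl)-4H-chromen-4-one F1. Its C8 hydroxyl is the only phenol not held in a hydrogen bond to the C4 carbonyl and should be methylated selectively (MeI, 1.1 equiv, K2CO3, acetone, argon, rt), which returns to the route at 14.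

Step 5. The most likely failures are metalation at the wrong site (C5, or ring B next to a methoxyl), fragmentation of the lithiated pyranone if it warms, and attack on the wrong carbonyl of 8. The fallback replaces deprotonation–addition by halogen–metal exchange on an isolable halide whose regiochemistry can be checked. It sets out from 5, which would be zincated with TMPZnCl·LiCl (THF, 25 °C) to chlorido[5-(methoxymethoxy)-4-oxo-6-(3,4,5-trimethoxyphenyl)-4H-pyran-2-yl]zinc F2. Quenching with I2 would give 6-iodo-3-(methoxymethoxy)-2-(3,4,5-trimethoxyphenyl)-4H-pyran-4-one F3. Exchange with iPrMgCl·LiCl (THF, −40 °C) would give chlorido[5-(methoxymethoxy)-4-oxo-6-(3,4,5-trimethoxyphenyl)-4H-pyran-2-yl]magnesium F4, which would be added to 8 at −78 °C and returns to the route at 10.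

Step 6. The most likely failure is sluggish etherification of the hindered tertiary alcohol, with base- or silver-promoted cleavage of the strained ring (retro-aldol-type C–C scission) taking over during a long reaction. The fallback avoids the neutral alcohol. It sets out from 5 and 8 as in step 5, but the reaction mixture is not quenched with NH4Cl. The alkoxide lithium 2-methoxy-1-[5-(methoxymethoxy)-4-oxo-6-(3,4,5-trimethoxyphenyl)-4H-pyran-2-yl]-4-oxocyclobut-2-en-1-olate F5 would be trapped at −78 °C with MeOTf (1.0 equiv, to spare the pyranone carbonyl), which returns to the route at 11.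

Step 3. The most likely failure is displacement of bromide from C2 by hydroxide or phosphate (addition–elimination on the vinylogous acyl bromide), together with protodeboronation of 4, outrunning the cross-coupling. The fallback reverses the polarity and dispenses with both the halide and the aqueous base. It sets out from 1, which would be protected (MOMCl, iPr2NEt, CH2Cl2) as 3-(methoxymethoxy)-4H-pyran-4-one F6. Zincation with TMPZnCl·LiCl should occur at C2, the ring hydrogen flanked by the ring oxygen and the acetal-bearing carbon, to give chlorido[3-(methoxymethoxy)-4-oxo-4H-pyran-2-yl]zinc F7. Negishi coupling of F7 with commercial 5-iodo-1,2,3-trimethoxybenzene (Pd(PPh3)4, THF, 50 °C) returns to the route at 5.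

## Further compounds

F1 | step 7 | 5,8-dihydroxy-7-methoxy-3-(methoxymethoxy)-2-(3,4,5-trimethoxyphenyl)-4H-chromen-4-one | O=c1c(OCOC)c(-c2cc(OC)c(OC)c(OC)c2)oc2c(O)c(OC)cc(O)c12
F2 | step 5 | chlorido[5-(methoxymethoxy)-4-oxo-6-(3,4,5-trimethoxyphenyl)-4H-pyran-2-yl]zinc | Cl[Zn]c1cc(=O)c(OCOC)c(-c2cc(OC)c(OC)c(OC)c2)o1
F3 | step 5 | 6-iodo-3-(methoxymethoxy)-2-(3,4,5-trimethoxyphenyl)-4H-pyran-4-one | COCOc1c(-c2cc(OC)c(OC)c(OC)c2)oc(I)cc1=O
F4 | step 5 | chlorido[5-(methoxymethoxy)-4-oxo-6-(3,4,5-trimethoxyphenyl)-4H-pyran-2-yl]magnesium | Cl[Mg]c1cc(=O)c(OCOC)c(-c2cc(OC)c(OC)c(OC)c2)o1
F5 | step 6 | lithium 2-methoxy-1-[5-(methoxymethoxy)-4-oxo-6-(3,4,5-trimethoxyphenyl)-4H-pyran-2-yl]-4-oxocyclobut-2-en-1-olate (racemic) | [Li+].COC1=CC(=O)C1([O-])c1cc(=O)c(OCOC)c(-c2cc(OC)c(OC)c(OC)c2)o1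
F6 | step 3 | 3-(methoxymethoxy)-4H-pyran-4-one | COCOc1coccc1=O
F7 | step 3 | chlorido[3-(methoxymethoxy)-4-oxo-4H-pyran-2-yl]zinc | COCOc1c([Zn]Cl)occc1=O
A1 | alternative 1 | 1-iodo-2,3,4,6-tetramethoxybenzene | COc1cc(OC)c(I)c(OC)c1OC
A2 | alternative 1 | 2-(benzyloxy)-1-(3,4,5-trimethoxyphenyl)ethan-1-one | COc1cc(C(=O)COCc2ccccc2)cc(OC)c1OC
A3 | alternative 1 | 2-(benzyloxy)-1-(2,3,4,6-tetramethoxyphenyl)-3-(3,4,5-trimethoxyphenyl)propane-1,3-dione (racemic, enolizable) | COc1cc(OC)c(C(=O)C(OCc2ccccc2)C(=O)c2cc(OC)c(OC)c(OC)c2)c(OC)c1OC
A4 | alternative 2 | 3,4,5-trimethoxy-2-[3-(3,4,5-trimethoxyphenyl)prop-2-ynoyl]phenyl methanesulfonate | COc1cc(OS(C)(=O)=O)c(C(=O)C#Cc2cc(OC)c(OC)c(OC)c2)c(OC)c1OC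
A5 | alternative 2 | 3-iodo-7,8-dimethoxy-4-oxo-2-(3,4,5-trimethoxyphenyl)-4H-chromen-5-yl methanesulfonate | O=c1c(I)c(-c2cc(OC)c(OC)c(OC)c2)oc2c(OC)c(OC)cc(OS(C)(=O)=O)c12
A6 | alternative 3 | (2E)-2-(benzyloxy)-3-[5-(benzyloxy)-2,3-dimethoxyphenoxy]-3-(3,4,5-trimethoxyphenyl)prop-2-enoic acid | OC(=O)/C(OCc1ccccc1)=C(\Oc1cc(OCc2ccccc2)cc(OC)c1OC)c1cc(OC)c(OC)c(OC)c1
A7 | alternative 3 | 3,5-bis(benzyloxy)-7,8-dimethoxy-2-(3,4,5-trimethoxyphenyl)-4H-chromen-4-one | O=c1c(OCc2ccccc2)c(-c2cc(OC)c(OC)c(OC)c2)oc2c(OC)c(OC)cc(OCc3ccccc3)c12
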